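(Readings and results are calculated from invented constants, and the scatter is random.)

Count the reagent.

| setting | dusk | winter | autumn | flask |
|---|---|---|---|---|
| starting material | 0.30 M | 0.30 M | 0.30 M | 0.30 M |
| second substrate | 0.30 M | 0.30 M | 0.30 M | 0.300 M |
| reagent | 0.54 M | 0.54 M | 1.1 M | 0.540 M |
| free catalyst | 42 mM | 66 mM | 30 mM | 30 mM |
| remark | run made earlier | run made earlier | run made earlier |  |

- dusk (time / min: target / %): 5.00: 2.5; 12.0: 6.9; 25.0: 12.6; 60.0: 22.6
- winter (time / min: target / %): 5.00: 3.6; 12.0: 8.4; 25.0: 16.8; 60.0: 31.9
- autumn (time / min: target / %): 8.00: 6.1; 20.0: 14.5; 40.0: 27.9; 60.0: 38.9

(standard deviation of a reading: 0.5 percentage points)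

- no earlier run changes the charge of second substrate; that part of a forecast is a guess

- apparent order in second substrate when 50 % of the starting material are converted (percent change of the rate of making target for one percent more second substrate charged)
- factor on the rate of making target when 50 % of the starting material are converted if free catalyst is charged twice over

Turn the free catalyst first. By hand, target should follow the catalyst charged. From the dusk run to the winter run the charge grows by a factor 1.57 and the target at 60.0 min by 1.41, so you read an order near 0.763.

Turn the reagent next. In the dusk run, target has used 12.6 % of the reagent by 60.0 min, if one goes per target, yet the pace after 25.0 min is 0.567 of the pace before. With about twice the reagent but also less free catalyst, the autumn run keeps 0.789 of its pace over its own last stretch, a reading above that of the dusk run. My guess is that second substrate takes reagent too, one for one.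

Turn the second substrate last; no run varies it, so go round twice. In the first round, counting one reagent per starting material converted and nothing else, the reckoning leaves 0.390 M of reagent at 50 % conversion of the flask's starting material. In the second, put the guess back in and you get the reagent margin, meaning reagent charged less second substrate charged less starting material converted: 0.0900 M. Reagent would then be the limiting reagent, since the two ask for 0.600 M, more than the 0.540 M charged. One percent more second substrate takes 3.33 percent of that margin, so with a rate in the first power of reagent I commit to an order near minus 3.33.

The forecast gives 1 and a doubling factor of 1.7, saying: “Second substrate was never varied, so its order is a guess”.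

The flask gives −2.8 and 2.62, reaching that conversion at 3.83 h.

    starting material + free catalyst ⇌ catalyst intermediate A (K = 3.90 L mol⁻¹, k = 0.0129 L mol⁻¹ s⁻¹)
    reagent + catalyst intermediate A → free catalyst + target (k = 0.00531 L mol⁻¹ s⁻¹)
    second substrate + free catalyst ⇌ catalyst intermediate B (K = 9.05 L mol⁻¹, k = 0.0635 L mol⁻¹ s⁻¹)
    reagent + catalyst intermediate B → free catalyst + second product (k = 0.0810 L mol⁻¹ s⁻¹)
    starting material + catalyst intermediate A → spent catalyst (k = 3.46 × 10⁻⁴ L mol⁻¹ s⁻¹)

Second substrate passes through catalyst intermediate B to second product and pays one reagent each time, which is the second round of the reckoning; the margin reads minus 3.33 where the flask gives −2.8. Now take the same flask with the passing of second substrate + free catalyst into catalyst intermediate B removed, both ways. Second substrate then touches neither reagent nor free catalyst, and in the largest single effect of those tried, not the whole reason, the order moves from −2.8 to 0.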